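All runs are simulated for substances that don't exist.

Our closed, stirred vessel holds a solid substrate that dissolves and meets a gas, held at a fixed saturation, to give target. The birch run is this very flask, followed up to 120 s.

- birch: solid substrate 18 mM; gas 1.4 mM (held); the very flask that is asked about, followed so far
- flask: solid substrate 18 mM; gas 1.4 mM (held); time 5.0 min

- birch (time / s: target / %, solid substrate / %): 10.0: 2.0, 63.2; 20.0: 3.2, 54.6; 30.0: 5.6, 53.0; 60.0: 14.2, 45.0; 120: 27.9, 30.9

(each reading ± 0.5 percentage points)

- solid substrate is a solid; its amount is given per volume of the solution
- what was read earlier has a scatter of 0.5 percentage points, one standard deviation
- at the start none of the gas is in solution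
- at the start none of the solid substrate is in solution

- north: doubling the saturation concentration of gas, all else as stated
- north-west: doubling the dissolution coefficient of the solid substrate, all else as stated
- north-east: doubling the solubility of the solid substrate, all else as stated
- south: doubling the transfer coefficient of the gas, all else as stated

1. how much target there is at 5.0 min, in percent of the solid substrate charged
2. the change that raises the amount of target at 5.0 min, in percent of the solid substrate charged most ("none" if none brings more than 2 percentage points) (north / north-west / north-east / south / none)
3. amount of target at 5.0 min, in percent of the solid substrate charged, after north-east

We reckon with what is left of the charge, not with what is made. In the birch flask, solid plus target holds near 58.8% from 30.0 s on, so 41.2% of the charge sits in solution. Target meanwhile climbs steadily. That gives the drain, 0.0446 mM s⁻¹, the concentration of charge turned into target each second while solid lies in the flask. This is a zero-order stretch, and it follows a lag of 7.40 s. The solid lasts until about 245 s. We then take what is left to decay at the drain over the amount in solution, 0.00601 s⁻¹, which leaves target at 70.5% at 5.0 min.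

Now the settings, by hand. If north-west halves the lag, which is far shorter than the time the solid lasts, it gains 0.92 percentage points. North doubles the drain and the decay, giving 94.9%. For north-east we assume, as a rough upper guess, that what is in solution and the drain both double and the decay stays as it is, and this assumption gives 82.4%. South doubles the drain if the passage of gas is slow and does little if it is fast, and the readings do not say which. We choose north, which gives more than north-east.

The forecast says 69% (65% to 73%), 80% after north-east (70% to 85%), and north: “Doubling gas saturation doubles the rate whether transfer or kinetics limits”. Our 70.5% is higher than its figure.

The flask gives 69.6%, and 80.6% after north-east. The gains are 26 points for north, the most, 23 points for south, 11 points for north-east and 0.83 points for north-west.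

    reagent → side product (k = 0.785 s⁻¹)
    dissolved substrate + reagent → target (k = 29.8 M⁻¹ s⁻¹)
    gas ⇌ reagent, rate k3*(csat - [reagent]) (kL = 0.162 s⁻¹)
    solid substrate ⇌ dissolved substrate, rate k4*(cs4 - [dissolved substrate]) while solid is left; crystals form when [dissolved substrate] > cs4 (solubility = 7.70 mM, k = 0.210 s⁻¹)

In this flask reagent stood at 0.194 mM at 0.500 min and 0.194 mM at 2.50 min, and the drain puts target at 35.3% at 2.50 min, where the flask has 35.0%. The neighbour flask is charged with 45 mM. The same drain in mM, taken over the same time, leaves 71.0% of that charge. That neighbour flask has 28.4% target at 5.00 min, with 72% of its charge left, solid or dissolved, and 54.9% of its charge still solid.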